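## Retrosynthetic overview

1. Target ⇐ Evans–Tishchenko step (C9 pyrrole ester and C11–OH together) ⇐ 9-hydroxy-11-ketone ⇐ key step: the C13–O bond of the oxolane bridge is made last on the skeleton, by a radical C–H etherification (C8 alkoxy radical, 1,5-hydrogen atom transfer from C13–H).
2. The 8,13-deoxy tricycle (rings A and B plus the ten-membered lactone) ⇐ transannular Diels–Alder reaction of an 18-membered tetraene macrolide ⇐ intramolecular Stille closure of C13–C14.
3. Linear stannane–iodide ⇐ ene–diene cross-metathesis (C4=C5) of a dienyl stannyl enone with an allyl ester carrying the (Z)-vinyl iodide.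
4. Building blocks: allyl acid (methyl (S)-glycidate + vinyl Grignard); iodide (methyl (R)-lactate, crotylboration, Stork–Zhao olefination); all-cis lactone (Evans anti-aldol, chelation-controlled dienylzinc addition).
5. Ring order: 18-membered macrocycle → rings A/B and ten-membered lactone in one cycloaddition → oxolane bridge (radical) → C9/C11 adjustment.

Assumption: positions are numbered as in nargenicin (C1 lactone carbonyl to C19 methyl); the auxiliary, organometallic transfer reagents and protecting-group reagents are treated as reagents.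

## Route

Step 1
Reactants: 1 methyl (2S)-oxirane-2-carboxylate; 2 bromo(ethenyl)magnesium
Product: 3 methyl (2S)-2-hydroxypent-4-enoate
Conditions: CuI (10 mol %), THF, −40 °C; aq. NH4Cl
Reagents that add atoms: none
Why: Copper-catalysed Grignard opening of the terminal epoxide (SN2 at the unsubstituted C3) leaves the C2 stereocentre of the glycidate untouched.

Step 2
Reactants: 3 methyl (2S)-2-hydroxypent-4-enoate
Product: 4 methyl (2S)-2-methoxypent-4-enoate
Conditions: MeI, Ag2O, 4 Å sieves, Et2O, 25 °C, dark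
Reagents that add atoms: iodomethane, CI
Why: Purdie methylation (Williamson-type) with silver oxide is non-basic, so the α-stereocentre does not epimerise.

Step 3
Reactants: 4 methyl (2S)-2-methoxypent-4-enoate
Product: 5 (2S)-2-methoxypent-4-enoic acid
Conditions: LiOH, THF/H2O 3:1, 0 °C; 1 M HCl to pH 3
Reagents that add atoms: lithium hydroxide, [Li+].[OH-]
Why: Saponification at 0 °C cleaves the methyl ester without enolising the α-alkoxy centre.

Step 4
Reactants: 6 methyl (2R)-2-hydroxypropanoate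
Product: 7 methyl (2R)-2-[(tert-butyldimethylsilyl)oxy]propanoate
Conditions: TBSCl, imidazole, DMF, 25 °C
Reagents that add atoms: tert-butyldimethylsilyl chloride, CC(C)(C)[Si](C)(C)Cl
Why: Standard silylation of the secondary alcohol; the C18 stereocentre comes unchanged from the lactate.

Step 5
Reactants: 7 methyl (2R)-2-[(tert-butyldimethylsilyl)oxy]propanoate
Product: 8 (2R)-2-[(tert-butyldimethylsilyl)oxy]propanal
Conditions: i-Bu2AlH (1.1 equiv), CH2Cl2, −78 °C; aq. potassium sodium tartrate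
Reagents that add atoms: none
Why: Partial ester reduction: the aluminium hemiacetal is stable at −78 °C and gives the aldehyde only on work-up, without loss of the α-stereocentre.

Step 6
Reactants: 8 (2R)-2-[(tert-butyldimethylsilyl)oxy]propanal
Product: 9 (2R,3S,4R)-2-[(tert-butyldimethylsilyl)oxy]-4-methylhex-5-en-3-ol
Conditions: (Z)-crotylboronic acid pinacol ester (1.5 equiv), toluene, 4 Å sieves, −78 → 25 °C, 36 h; aq. NaHCO3
Reagents that add atoms: (Z)-crotylboronic acid pinacol ester, C/C=C\CB1OC(C)(C)C(C)(C)O1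
Why: Allylboration through a closed chair (Zimmerman–Traxler) transition state: the Z-crotyl geometry sets C16/C17 syn and Felkin–Anh (Cornforth) attack on the α-silyloxy aldehyde sets C17/C18 anti.

Step 7
Reactants: 9 (2R,3S,4R)-2-[(tert-butyldimethylsilyl)oxy]-4-methylhex-5-en-3-ol
Product: 10 (2R,3S,4R)-2-[(tert-butyldimethylsilyl)oxy]-4-methyl-3-[(trimethylsilyl)oxy]hex-5-ene
Conditions: TMSCl, imidazole, CH2Cl2, 0 °C
Reagents that add atoms: chlorotrimethylsilane, C[Si](C)(C)Cl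
Why: Temporary silylation of the C17 carbinol so that the β-oxy aldehyde of the next two steps cannot undergo retro-aldol cleavage or elimination.

Step 8
Reactants: 10 (2R,3S,4R)-2-[(tert-butyldimethylsilyl)oxy]-4-methyl-3-[(trimethylsilyl)oxy]hex-5-ene
Product: 11 (2S,3S,4R)-4-[(tert-butyldimethylsilyl)oxy]-2-methyl-3-[(trimethylsilyl)oxy]pentanal
Conditions: O3, CH2Cl2, −78 °C; PPh3, −78 → 25 °C; used crude
Reagents that add atoms: ozone, [O-][O+]=O
Why: Ozonolysis with reductive work-up cleaves the only olefin, and the α-methyl aldehyde is carried on crude to avoid epimerisation.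

Step 9
Reactants: 11 (2S,3S,4R)-4-[(tert-butyldimethylsilyl)oxy]-2-methyl-3-[(trimethylsilyl)oxy]pentanal
Product: 13 (2R,3S,4R,5Z)-2-[(tert-butyldimethylsilyl)oxy]-6-iodo-4-methylhept-5-en-3-ol, via TMS ether 12 (not isolated)
Conditions: [Ph3PCH(I)CH3]I, NaN(SiMe3)2, THF, −78 → −20 °C; 11, −78 °C; then 10 % aq. citric acid/THF, 25 °C
Reagents that add atoms: (1-iodoethyl)triphenylphosphonium iodide, CC(I)[P+](c1ccccc1)(c1ccccc1)c1ccccc1.[I-]
Why: Stork–Zhao olefination (Wittig reaction of the α-iodo ylide) gives the (Z)-2-iodoalkene with iodine cis to C16, the geometry needed for C14=C15, and the labile TMS ether falls off in the acidic work-up.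

Step 10
Reactants: 13 (2R,3S,4R,5Z)-2-[(tert-butyldimethylsilyl)oxy]-6-iodo-4-methylhept-5-en-3-ol; 5 (2S)-2-methoxypent-4-enoic acid
Product: 15 (2R,3S,4R,5Z)-2-[(tert-butyldimethylsilyl)oxy]-6-iodo-4-methylhept-5-en-3-yl (2S)-2-methoxypent-4-enoate, via mixed anhydride 14 (not isolated)
Conditions: 5, 2,4,6-trichlorobenzoyl chloride, Et3N, toluene, 25 °C; then 13, DMAP, 25 °C
Reagents that add atoms: none
Why: Yamaguchi esterification through the mixed anhydride acylates the hindered C17 alcohol; no stereocentre is involved.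

Step 11
Reactants: 15 (2R,3S,4R,5Z)-2-[(tert-butyldimethylsilyl)oxy]-6-iodo-4-methylhept-5-en-3-yl (2S)-2-methoxypent-4-enoate
Product: 17 (2R,3S,4R,5Z)-2-acetoxy-6-iodo-4-methylhept-5-en-3-yl (2S)-2-methoxypent-4-enoate, via C18 alcohol 16 (not isolated)
Conditions: HF·pyridine, pyridine/THF, 0 → 25 °C; then Ac2O, DMAP, 25 °C
Reagents that add atoms: acetic anhydride, CC(=O)OC(C)=O
Why: Fluoride desilylation followed in the same flask by acetylation fixes the C18 acetate before acyl migration can occur.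

Step 12
Reactants: 18 propanoyl chloride
Product: 19 (4R)-4-benzyl-3-propanoyl-1,3-oxazolidin-2-one
Conditions: (4R)-4-benzyl-1,3-oxazolidin-2-one, Et3N, DMAP (cat.), CH2Cl2, 0 → 25 °C
Reagents that add atoms: (4R)-4-benzyl-1,3-oxazolidin-2-one, O=C1N[C@H](Cc2ccccc2)CO1
Why: DMAP-catalysed N-acylation of the auxiliary (acyl substitution).

Step 13
Reactants: 19 (4R)-4-benzyl-3-propanoyl-1,3-oxazolidin-2-one; 20 (2E)-but-2-enal
Product: 22 (4R)-4-benzyl-3-[(2S,3S,4E)-3-hydroxy-2-methylhex-4-enoyl]-1,3-oxazolidin-2-one, via O-TMS aldol 21 (not isolated)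
Conditions: MgCl2 (0.2 equiv), Et3N, TMSCl, EtOAc, 25 °C; then THF/1 M HCl 5:1
Reagents that add atoms: none
Why: Evans magnesium-halide-catalysed direct anti-aldol: the chelated Z-enolate adds to the enal through a boat transition state on the face anti to the benzyl group, setting C10 and the anti C9 carbinol, and silylation of the aldolate drives turnover.

Step 14
Reactants: 22 (4R)-4-benzyl-3-[(2S,3S,4E)-3-hydroxy-2-methylhex-4-enoyl]-1,3-oxazolidin-2-one
Product: 23 (4R)-4-benzyl-3-[(2S,3S,4E)-3-[(tert-butyldimethylsilyl)oxy]-2-methylhex-4-enoyl]-1,3-oxazolidin-2-one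
Conditions: TBSOTf, 2,6-lutidine, CH2Cl2, −78 → 0 °C
Reagents that add atoms: tert-butyldimethylsilyl trifluoromethanesulfonate, CC(C)(C)[Si](C)(C)OS(=O)(=O)C(F)(F)F
Why: Silylation of the C9 hydroxyl with a group that offers no hydrogen within reach of the later C8 alkoxy radical (a benzyl or acetal ether would be attacked by 1,5-transfer).

Step 15
Reactants: 23 (4R)-4-benzyl-3-[(2S,3S,4E)-3-[(tert-butyldimethylsilyl)oxy]-2-methylhex-4-enoyl]-1,3-oxazolidin-2-one
Product: 24 (4R)-4-benzyl-3-[(2S,3R)-3-[(tert-butyldimethylsilyl)oxy]-2-methyl-4-oxobutanoyl]-1,3-oxazolidin-2-one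
Conditions: O3, CH2Cl2, −78 °C; PPh3; used crude
Reagents that add atoms: ozone, [O-][O+]=O
Why: Ozonolysis excises the propenyl group and unveils the C8 aldehyde.

Step 16
Reactants: 24 (4R)-4-benzyl-3-[(2S,3R)-3-[(tert-butyldimethylsilyl)oxy]-2-methyl-4-oxobutanoyl]-1,3-oxazolidin-2-one; 25 but-1-en-3-yne
Product: 29 (3S,4R,5R)-5-[(1E)-buta-1,3-dien-1-yl]-4-[(tert-butyldimethylsilyl)oxy]-3-methyloxolan-2-one, via dienylzirconocene 26 (not isolated), via dienylmethylzinc 27 (not isolated), via hydroxy imide 28 (not isolated)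
Conditions: 25, Cp2Zr(H)Cl, CH2Cl2, 25 °C; Me2Zn, toluene, −78 °C; EtZnCl (from Et2Zn + ZnCl2, 1.5 equiv) and 24, −30 → 0 °C; then Et3N, DMAP (cat.), 25 °C; aq. NH4Cl
Reagents that add atoms: none
Why: Hydrozirconation of the alkyne and Zr→Zn transmetalation give the (E)-dienylzinc, which adds under chelation (Cram-chelate) control because the alkylzinc chloride bridges the aldehyde and the C9 silyloxy oxygen, so C8 forms syn to C9–O (8R), and the alkoxide then displaces the oxazolidinone by 5-exo acyl transfer to give the all-cis lactone.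

Step 17
Reactants: 29 (3S,4R,5R)-5-[(1E)-buta-1,3-dien-1-yl]-4-[(tert-butyldimethylsilyl)oxy]-3-methyloxolan-2-one
Product: 30 (1E,4S,5R,6R,7E)-5-[(tert-butyldimethylsilyl)oxy]-6-hydroxy-4-methyl-1-(tributylstannyl)deca-1,7,9-trien-3-one
Conditions: (E)-1,2-bis(tributylstannyl)ethene, n-BuLi, THF, −78 °C; then 29, −78 °C; aq. NH4Cl at −78 °C
Reagents that add atoms: (E)-1,2-bis(tributylstannyl)ethene, CCCC[Sn](CCCC)(CCCC)/C=C/[Sn](CCCC)(CCCC)CCCC
Why: Acyl substitution on the lactone: the lithium lactolate is stable at −78 °C, so the (E)-stannylvinyllithium adds once and work-up releases the γ-hydroxy (E)-β-stannyl enone with C8–C10 untouched.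

Step 18
Reactants: 30 (1E,4S,5R,6R,7E)-5-[(tert-butyldimethylsilyl)oxy]-6-hydroxy-4-methyl-1-(tributylstannyl)deca-1,7,9-trien-3-one; 17 (2R,3S,4R,5Z)-2-acetoxy-6-iodo-4-methylhept-5-en-3-yl (2S)-2-methoxypent-4-enoate
Product: 31 (2R,3S,4R,5Z)-2-acetoxy-6-iodo-4-methylhept-5-en-3-yl (2S,4E,6E,8R,9R,10S,12E)-9-[(tert-butyldimethylsilyl)oxy]-8-hydroxy-2-methoxy-10-methyl-11-oxo-13-(tributylstannyl)trideca-4,6,12-trienoate
Conditions: second-generation Hoveyda–Grubbs catalyst RuCl2(H2IMes)(=CH-C6H4-2-O-i-Pr) (10 mol %), 17 (1.5 equiv), 1,4-benzoquinone (20 mol %), CH2Cl2, 35 °C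
Reagents that add atoms: none
Why: Ene–diene cross-metathesis: the carbene loads on the allyl group of 17 and reacts with the terminal olefin of the diene (the internal one next to the carbinol is hindered) to give the (4E,6E)-diene, while the trisubstituted vinyl iodide and the bulky β-stannyl enone are inert and the latter is too poor a dienophile to cycloadd early.

Step 19
Reactants: 31 (the linear stannane–iodide of step 18)
Product: 33 8,13-deoxy tricycle (cis-fused octalin bridged by the ten-membered lactone; 8-OH, 9-OTBS, 11-ketone, 18-OAc; 2S,4S,7R,8R,9R,10S,12S,13R,14Z,16R,17S,18R), via macrocycle 32 (not isolated)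
Conditions: Pd2(dba)3 (10 mol %), AsPh3 (40 mol %), DMF/THF 1:1 (1 mM), 40 °C; then 80 °C
Reagents that add atoms: none
Why: Intramolecular Stille coupling (retention at both alkenes) closes the 18-membered ring, and its (4E,6E)-diene and (12E)-enone then undergo the transannular Diels–Alder reaction in the ketone-endo, cis-fused mode known for 1,7,9-decatrien-3-ones, with C9–OTBS and C10–Me on the face away from the stacked π systems, which sets C4, C7, C12 and C13 (H-13 syn to O-8) and forms rings A and B and the ten-membered lactone together.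

Step 20
Reactants: 33 (the 8,13-deoxy tricycle of step 19)
Product: 34 oxolane-bridged tetracycle (8,13-ether; 9-OTBS, 11-ketone, 18-OAc; 13S)
Conditions: PhI(OAc)2 (2 equiv), I2 (1 equiv), cyclohexane/CH2Cl2 3:1 (5 mM), visible light (tungsten lamp), 25 °C
Reagents that add atoms: none
Why: Suárez hypoiodite reaction: homolysis of the C8 O–I bond gives the alkoxy radical, which abstracts the syn, tertiary allylic H-13 through a six-membered transition state (1,5-hydrogen atom transfer), and after iodine transfer/oxidation of the allyl radical the same oxygen closes the five-membered ether at C13 (C15 would need a seven-membered ring), a ring that can only be cis-fused and so fixes C13 as S.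

Step 21
Reactants: 34 (the oxolane-bridged tetracycle of step 20)
Product: 35 9-hydroxy-11-ketone (18-O-acetyl-11-dehydro-9-O-de(pyrrolylcarbonyl)nargenicin)
Conditions: HF·pyridine, THF, 0 → 25 °C
Reagents that add atoms: none
Why: Fluoride cleavage of the C9 silyl ether; acetate, lactone, ether bridge and ketone are inert to HF·pyridine.

Step 22
Reactants: 35 (the 9-hydroxy-11-ketone of step 21); 36 1H-pyrrole-2-carbaldehyde
Product: 37 18-O-acetyl-nargenicin
Conditions: 36 (5 equiv), SmI2 (0.3 equiv), THF, −10 °C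
Reagents that add atoms: none
Why: Evans–Tishchenko reaction: the samarium-bound hemiacetal formed from 36 and the axial C9 hydroxyl delivers hydride intramolecularly to the same face of the C11 ketone through a six-membered chair, giving the 1,3-anti C11 alcohol (11R) and the C9 pyrrole-2-carboxylate in one operation.

## Compound list

1 | methyl (2S)-oxirane-2-carboxylate | COC(=O)[C@@H]1CO1 | starting material
2 | bromo(ethenyl)magnesium | C=C[Mg]Br | starting material
3 | methyl (2S)-2-hydroxypent-4-enoate | COC(=O)[C@@H](O)CC=C | intermediate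
4 | methyl (2S)-2-methoxypent-4-enoate | COC(=O)[C@@H](OC)CC=C | intermediate
5 | (2S)-2-methoxypent-4-enoic acid | OC(=O)[C@@H](OC)CC=C | intermediate
6 | methyl (2R)-2-hydroxypropanoate | C[C@@H](O)C(=O)OC | starting material
7 | methyl (2R)-2-[(tert-butyldimethylsilyl)oxy]propanoate | C[C@@H](O[Si](C)(C)C(C)(C)C)C(=O)OC | intermediate
8 | (2R)-2-[(tert-butyldimethylsilyl)oxy]propanal | C[C@@H](O[Si](C)(C)C(C)(C)C)C=O | intermediate
9 | (2R,3S,4R)-2-[(tert-butyldimethylsilyl)oxy]-4-methylhex-5-en-3-ol | C=C[C@@H](C)[C@H](O)[C@@H](C)O[Si](C)(C)C(C)(C)C | intermediate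
10 | (2R,3S,4R)-2-[(tert-butyldimethylsilyl)oxy]-4-methyl-3-[(trimethylsilyl)oxy]hex-5-ene | C=C[C@@H](C)[C@H](O[Si](C)(C)C)[C@@H](C)O[Si](C)(C)C(C)(C)C | intermediate
11 | (2S,3S,4R)-4-[(tert-butyldimethylsilyl)oxy]-2-methyl-3-[(trimethylsilyl)oxy]pentanal | O=C[C@@H](C)[C@H](O[Si](C)(C)C)[C@@H](C)O[Si](C)(C)C(C)(C)C | intermediate
12 | (2R,3S,4R,5Z)-2-[(tert-butyldimethylsilyl)oxy]-6-iodo-4-methyl-3-[(trimethylsilyl)oxy]hept-5-ene | I/C(C)=C\[C@@H](C)[C@H](O[Si](C)(C)C)[C@@H](C)O[Si](C)(C)C(C)(C)C | intermediate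
13 | (2R,3S,4R,5Z)-2-[(tert-butyldimethylsilyl)oxy]-6-iodo-4-methylhept-5-en-3-ol | I/C(C)=C\[C@@H](C)[C@H](O)[C@@H](C)O[Si](C)(C)C(C)(C)C | intermediate
14 | (2S)-2-methoxypent-4-enoic 2,4,6-trichlorobenzoic anhydride | O=C(OC(=O)[C@@H](OC)CC=C)c1c(Cl)cc(Cl)cc1Cl | intermediate
15 | (2R,3S,4R,5Z)-2-[(tert-butyldimethylsilyl)oxy]-6-iodo-4-methylhept-5-en-3-yl (2S)-2-methoxypent-4-enoate | I/C(C)=C\[C@@H](C)[C@@H]([C@@H](C)O[Si](C)(C)C(C)(C)C)OC(=O)[C@@H](OC)CC=C | intermediate
16 | (2R,3S,4R,5Z)-2-hydroxy-6-iodo-4-methylhept-5-en-3-yl (2S)-2-methoxypent-4-enoate | I/C(C)=C\[C@@H](C)[C@@H]([C@@H](C)O)OC(=O)[C@@H](OC)CC=C | intermediate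
17 | (2R,3S,4R,5Z)-2-acetoxy-6-iodo-4-methylhept-5-en-3-yl (2S)-2-methoxypent-4-enoate | I/C(C)=C\[C@@H](C)[C@@H]([C@@H](C)OC(C)=O)OC(=O)[C@@H](OC)CC=C | intermediate
18 | propanoyl chloride | CCC(Cl)=O | starting material
19 | (4R)-4-benzyl-3-propanoyl-1,3-oxazolidin-2-one | CCC(=O)N1[C@H](Cc2ccccc2)COC1=O | intermediate
20 | (2E)-but-2-enal | C/C=C/C=O | starting material
21 | (4R)-4-benzyl-3-[(2S,3S,4E)-2-methyl-3-[(trimethylsilyl)oxy]hex-4-enoyl]-1,3-oxazolidin-2-one | C/C=C/[C@H](O[Si](C)(C)C)[C@H](C)C(=O)N1[C@H](Cc2ccccc2)COC1=O | intermediate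
22 | (4R)-4-benzyl-3-[(2S,3S,4E)-3-hydroxy-2-methylhex-4-enoyl]-1,3-oxazolidin-2-one | C/C=C/[C@H](O)[C@H](C)C(=O)N1[C@H](Cc2ccccc2)COC1=O | intermediate
23 | (4R)-4-benzyl-3-[(2S,3S,4E)-3-[(tert-butyldimethylsilyl)oxy]-2-methylhex-4-enoyl]-1,3-oxazolidin-2-one | C/C=C/[C@H](O[Si](C)(C)C(C)(C)C)[C@H](C)C(=O)N1[C@H](Cc2ccccc2)COC1=O | intermediate
24 | (4R)-4-benzyl-3-[(2S,3R)-3-[(tert-butyldimethylsilyl)oxy]-2-methyl-4-oxobutanoyl]-1,3-oxazolidin-2-one | O=C[C@H](O[Si](C)(C)C(C)(C)C)[C@H](C)C(=O)N1[C@H](Cc2ccccc2)COC1=O | intermediate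
25 | but-1-en-3-yne | C=CC#C | starting material
26 | chloro[(1E)-buta-1,3-dien-1-yl]bis(cyclopentadienyl)zirconium | C=C/C=C/[Zr](Cl)(C1C=CC=C1)C1C=CC=C1 | intermediate
27 | [(1E)-buta-1,3-dien-1-yl](methyl)zinc | C=C/C=C/[Zn]C | intermediate
28 | (4R)-4-benzyl-3-[(2S,3R,4R,5E)-3-[(tert-butyldimethylsilyl)oxy]-4-hydroxy-2-methylocta-5,7-dienoyl]-1,3-oxazolidin-2-one | C=C/C=C/[C@@H](O)[C@H](O[Si](C)(C)C(C)(C)C)[C@H](C)C(=O)N1[C@H](Cc2ccccc2)COC1=O | intermediate
29 | (3S,4R,5R)-5-[(1E)-buta-1,3-dien-1-yl]-4-[(tert-butyldimethylsilyl)oxy]-3-methyloxolan-2-one | C=C/C=C/[C@H]1OC(=O)[C@@H](C)[C@H]1O[Si](C)(C)C(C)(C)C | intermediate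
30 | (1E,4S,5R,6R,7E)-5-[(tert-butyldimethylsilyl)oxy]-6-hydroxy-4-methyl-1-(tributylstannyl)deca-1,7,9-trien-3-one | CCCC[Sn](CCCC)(CCCC)/C=C/C(=O)[C@@H](C)[C@@H](O[Si](C)(C)C(C)(C)C)[C@H](O)/C=C/C=C | intermediate
31 | (2R,3S,4R,5Z)-2-acetoxy-6-iodo-4-methylhept-5-en-3-yl (2S,4E,6E,8R,9R,10S,12E)-9-[(tert-butyldimethylsilyl)oxy]-8-hydroxy-2-methoxy-10-methyl-11-oxo-13-(tributylstannyl)trideca-4,6,12-trienoate | CCCC[Sn](CCCC)(CCCC)/C=C/C(=O)[C@@H](C)[C@@H](O[Si](C)(C)C(C)(C)C)[C@H](O)/C=C/C=C/C[C@H](OC)C(=O)O[C@H]([C@@H](C)OC(C)=O)[C@H](C)/C=C(/C)I | intermediate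
32 | (3S,5E,7E,9R,10R,11S,13E,15Z,17R,18S)-18-[(1R)-1-acetoxyethyl]-10-[(tert-butyldimethylsilyl)oxy]-9-hydroxy-3-methoxy-11,15,17-trimethyl-1-oxacyclooctadeca-5,7,13,15-tetraene-2,12-dione | CO[C@H]1C/C=C/C=C/[C@@H](O)[C@H](O[Si](C)(C)C(C)(C)C)[C@H](C)C(=O)/C=C/C(C)=C\[C@@H](C)[C@@H]([C@@H](C)OC(C)=O)OC1=O | intermediate
33 | 8,13-deoxy tricycle: cis-fused octalin with ten-membered lactone, 8-OH, 9-OTBS, 11-ketone, 18-OAc (2S,4S,7R,8R,9R,10S,12S,13R,14Z,16R,17S,18R) | CO[C@H]1C[C@H]2C=C[C@H]3[C@@H](O)[C@H](O[Si](C)(C)C(C)(C)C)[C@H](C)C(=O)[C@H]3[C@@H]2/C(C)=C\[C@@H](C)[C@@H]([C@@H](C)OC(C)=O)OC1=O | intermediate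
34 | 18-O-acetyl-9-O-(tert-butyldimethylsilyl)-11-dehydro-9-O-de(pyrrolylcarbonyl)nargenicin (8,13-ether closed; 13S) | CO[C@H]1C[C@H]2C=C[C@H]3[C@H]4O[C@]2(/C(C)=C\[C@@H](C)[C@@H]([C@@H](C)OC(C)=O)OC1=O)[C@@H]3C(=O)[C@@H](C)[C@H]4O[Si](C)(C)C(C)(C)C | intermediate
35 | 18-O-acetyl-11-dehydro-9-O-de(pyrrolylcarbonyl)nargenicin (9-hydroxy-11-ketone) | CO[C@H]1C[C@H]2C=C[C@H]3[C@H]4O[C@]2(/C(C)=C\[C@@H](C)[C@@H]([C@@H](C)OC(C)=O)OC1=O)[C@@H]3C(=O)[C@@H](C)[C@H]4O | intermediate
36 | 1H-pyrrole-2-carbaldehyde | O=Cc1ccc[nH]1 | starting material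
37 | 18-O-acetyl-nargenicin | CO[C@H]1C[C@H]2C=C[C@H]3[C@H]4O[C@]2(/C(C)=C\[C@@H](C)[C@@H]([C@@H](C)OC(C)=O)OC1=O)[C@@H]3[C@H](O)[C@@H](C)[C@H]4OC(=O)c1ccc[nH]1 | target

## Step count and risks

Total steps: 22. Longest linear sequence: 13 (steps 4–11, then 18–22).

**Step 20 (radical C–H etherification).** Risks are β-scission of the C8 alkoxy radical toward the allylic C7 radical, and iodine chemistry on the two olefins. Fallback, setting out from 33 and coming back at 34: replace the one-pot hypoiodite reaction by a halogen-free radical group transfer followed by a separate ionic ring closure. Benzenesulfenyl chloride and Et3N convert 33 into the C8 O-benzenesulfenate F1. Irradiation (with catalytic hexabutyldistannane) starts a chain in which the alkoxy radical abstracts H-13 and the C13 radical takes PhS from a second sulfenate, giving the 13-phenylthio-8-alcohol F2 (either C13 epimer serves). S-methylation (MeOTf, 2,6-di-tert-butylpyridine) ionises the tertiary allylic sulfide and the C8 hydroxyl closes the oxolane to give 34.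

**Step 18 (ene–diene cross-metathesis of two advanced partners).** Risks are homodimerisation, E/Z mixtures and attack at the internal diene olefin. Fallback, setting out from 30 and 17 and coming back at 33: reverse the order of the two couplings. An intermolecular Stille coupling (Pd(PPh3)4, copper thiophene-2-carboxylate, DMF, 0 °C) gives the acyclic pentaene F3. Ring-closing ene–diene metathesis at 25 °C and 1 mM (second-generation Grubbs catalyst RuCl2(=CHPh)(PCy3)(H2IMes)) then gives macrocycle 32, which cyclises to 33 on warming. F3 must be kept cold and used at once, because its open-chain dienone can undergo an untethered intramolecular Diels–Alder reaction.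

**Step 16 (chelation-controlled dienylzinc addition to an α-silyloxy aldehyde).** The risk is low diastereoselectivity at C8. Fallback, setting out from 24 and coming back at 29: set C8 by ketone reduction instead. Adding 27 without the chelating Lewis acid and quenching at −78 °C gives 28 mixed with its C8 epimer F4. Dess–Martin periodinane oxidises the mixture to the dienone F5. Luche reduction (NaBH4, CeCl3, MeOH, −78 °C) under Felkin–Anh control returns the 8,9-syn alcohol 28, which lactonises (Et3N, DMAP) to 29.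

Further compounds

F1 | step 20 | C8 O-benzenesulfenate of 33 | CO[C@H]1C[C@H]2C=C[C@H]3[C@@H](OSc4ccccc4)[C@H](O[Si](C)(C)C(C)(C)C)[C@H](C)C(=O)[C@H]3[C@@H]2/C(C)=C\[C@@H](C)[C@@H]([C@@H](C)OC(C)=O)OC1=O
F2 | step 20 | 13-phenylthio-8-alcohol derived from 33 | CO[C@H]1C[C@H]2C=C[C@H]3[C@@H](O)[C@H](O[Si](C)(C)C(C)(C)C)[C@H](C)C(=O)[C@H]3[C@]2(Sc4ccccc4)/C(C)=C\[C@@H](C)[C@@H]([C@@H](C)OC(C)=O)OC1=O
F3 | step 18 | acyclic pentaene: (2R,3S,4R,5Z,7E,10S,11R,12R,13E)-2-acetoxy-11-[(tert-butyldimethylsilyl)oxy]-12-hydroxy-4,6,10-trimethyl-9-oxohexadeca-5,7,13,15-tetraen-3-yl (2S)-2-methoxypent-4-enoate | C=C/C=C/[C@@H](O)[C@H](O[Si](C)(C)C(C)(C)C)[C@H](C)C(=O)/C=C/C(C)=C\[C@@H](C)[C@@H]([C@@H](C)OC(C)=O)OC(=O)[C@@H](OC)CC=C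
F4 | step 16 | (4R)-4-benzyl-3-[(2S,3R,4S,5E)-3-[(tert-butyldimethylsilyl)oxy]-4-hydroxy-2-methylocta-5,7-dienoyl]-1,3-oxazolidin-2-one (C8 epimer of 28) | C=C/C=C/[C@H](O)[C@H](O[Si](C)(C)C(C)(C)C)[C@H](C)C(=O)N1[C@H](Cc2ccccc2)COC1=O
F5 | step 16 | (4R)-4-benzyl-3-[(2S,3R,5E)-3-[(tert-butyldimethylsilyl)oxy]-2-methyl-4-oxoocta-5,7-dienoyl]-1,3-oxazolidin-2-one | C=C/C=C/C(=O)[C@H](O[Si](C)(C)C(C)(C)C)[C@H](C)C(=O)N1[C@H](Cc2ccccc2)COC1=O
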